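The data stem from a simulated flask for substances that don't exist; scatter was added.

Divide each run's partner charge by its starting-material charge before looking at any curve, and call the result the partner equivalents.

| setting | ash | larch | alder | elm | noon | midnight |
|---|---|---|---|---|---|---|
| starting material | 0.24 M | 0.24 M | 0.24 M | 0.56 M | 0.80 M | 0.24 M |
| partner | 0.25 M | 0.31 M | 0.41 M | 0.288 M | 0.400 M | 0.288 M |
| remark | run made earlier | run made earlier | run made earlier | run made earlier |  |  |
| time |  |  |  |  | 10 h | 20 h |

| run | time / h | product / % | starting material / % |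
|---|---|---|---|
| ash | 1.33 | 1.5 | 79.0 |
| ash | 4.00 | 5.8 | 57.2 |
| ash | 6.00 | 8.4 | 49.6 |
| ash | 10.0 | 12.1 | 41.0 |
| ash | 15.0 | 14.2 | 35.5 |
| larch | 1.00 | 1.5 | 79.4 |
| larch | 2.00 | 3.4 | 66.6 |
| larch | 4.00 | 8.4 | 50.5 |
| larch | 8.00 | 15.1 | 35.6 |
| larch | 15.0 | 19.2 | 27.3 |
| alder | 1.00 | 2.4 | 74.0 |
| alder | 2.00 | 5.4 | 57.7 |
| alder | 4.00 | 12.5 | 40.1 |
| alder | 8.00 | 21.3 | 25.9 |
| alder | 15.0 | 27.6 | 16.9 |
| elm | 1.00 | 0.9 | 82.7 |
| elm | 2.00 | 2.2 | 73.3 |
| elm | 4.00 | 3.9 | 65.3 |
| elm | 8.00 | 4.9 | 59.9 |
| elm | 15.0 | 5.2 | 57.0 |

(standard deviation of a reading: 0.3 percentage points)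

* the winner by amount of product, in percent of the starting material charged; "neither" if no more than 2 percentage points parts them (noon / midnight / neither)
* how much product is there at the end, in percent of the starting material charged: noon
* how much product is there at the end, in percent of the starting material charged: midnight

I set the earlier runs in that order:

| run | partner equivalents | product at 15.0 h |
|---|---|---|
| elm | 0.514 | 5.2% |
| ash | 1.04 | 14.2% |
| larch | 1.29 | 19.2% |
| alder | 1.71 | 27.6% |

Reading down, I saw product climb with the equivalents. In elm, partner was the limiting reagent, with 0.288 M against 0.56 M of starting material. From ash to alder, all charged with 0.24 M of starting material and read at 15.0 h, product rose 20 percentage points per added equivalent; that rise, the yield per equivalent, became my rule for that charge and time. Ash to larch gave 20 points, and elm to ash, where the charge of starting material differs as well, gave 17 points.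

Then I asked how the gains drifted. Ash still gained 2.1 points over its last 5.00 h, while elm gained 0.3 points over its last 7.00 h.

Noon has 0.500 equivalents, close to elm, so I reckoned 4.91% from elm, as a rough estimate, since noon is charged with 0.80 M of starting material against elm's 0.56 M and stops at 10 h. Midnight has 1.20, which from ash gave 17.4%, and adding ash's last gain for the further 5.00 h gave 19.5%.

The forecast said 4.3% for noon, below mine, and 18.3% for midnight, inside my span. It named midnight the winner, holding that elm “stalls once the partner is nearly gone”.

The flask gave 5.17% for noon and 18.8% for midnight, so midnight won. Starting from ash at 14.2%, moving the partner charge to midnight's gave 17.6%, while moving the time gave 15.1%. The yield per equivalent times the difference in equivalents gives 14 points between noon and midnight; these flasks, which also differ in starting material and time, stand 14 points apart, clear of the 2 points margin.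

    starting material + partner ⇌ intermediate A (K = 6.40 /M, k = 1.20 × 10⁻⁴ /M/s)
    starting material + partner → intermediate B (k = 1.10 × 10⁻⁴ /M/s)
    intermediate A ⇌ intermediate C (K = 0.820, k = 2.60 × 10⁻⁵ /s)
    partner + intermediate A ⇌ intermediate D (K = 3.30 /M, k = 6.90 × 10⁻⁵ /M/s)
    partner + intermediate B ⇌ product (K = 14.0 /M, k = 2.70 × 10⁻⁴ /M/s)

A neighbour of midnight with 0.17 M of partner has 0.708 equivalents, so the rule, counted down from ash, gives 7.56%. That flask gave 7.91%.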